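## The problem

Isocardopatine 13 is a meso compound: a cyclobutane whose adjacent carbons C1 and C2 each carry a (2,2'-bithiophen-5-yl)ethynyl arm on the same face, while C3 and C4 are plain methylenes. The only stereochemical task is the cis relation of C1 and C2 (1R,2S); no absolute configuration is involved, but cis is the more strained arrangement, so any intermediate in which C1 or C2 is acidic, cationic or a long-lived radical will drift to trans. Because the substituents are thin, linear alkynes, one centre cannot be relied on to direct the other in a stepwise construction; the relation has to be made in one event or carried over from a ring in which it is easy to fix. The fragile parts are the electron-rich bithiophenes (oxidants, electrophiles, strong acid, light), the alkynes (terminal C–H toward CuI and electrophilic iodine) and the cis-1,2-dialkynylcyclobutane itself, a strained 1,5-diyne that should not be heated for long. The two identical aryl–alkyne bonds call for a late twofold Sonogashira coupling, which reduces the core to cis-1,2-diethynylcyclobutane 12, a volatile C8 hydrocarbon best made and consumed in one flask. The feature that opens the key step is that C1 and C2 are both propargylic methines, bonded to each other and tied 1,4 through C4 and C3: the C1–C2 bond is the bond that a 1,4-biradical with two propargyl-stabilised ends would form, and a cis-2,5-dialkynylpyrrolidine releases that biradical when its nitrogen leaves as N2.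

## Retrosynthesis

**13 to 10 and 11.** The two C(sp)–C(sp2) bonds between the alkynes and the bithiophenes are cut first. Cutting here, and not carrying the heteroaryl groups through the synthesis, keeps the oxidisable bithiophenes away from the oxidative ring contraction. The pieces are two molecules of commercial 5-bromo-2,2'-bithiophene 11 and the silyl-capped C8 core 10, cis-1,2-bis[(triisopropylsilyl)ethynyl]cyclobutane. The forward reaction has to unmask 10 to the volatile diyne 12 and couple it at both ends in the same flask, at a temperature that spares the strained 1,5-diyne.

**10 to 8 (through 9).** The C1–C2 bond of the cyclobutane is cut and a nitrogen atom is placed between the two carbons, giving cis-2,5-bis[(triisopropylsilyl)ethynyl]pyrrolidine 8. Of the four ring bonds, only C1–C2 joins two radical-stabilising positions, so it is the natural bond for a biradical collapse. Cutting C1–C4 and C2–C3 instead leads to [2+2] chemistry that either gives no control of cis (enyne dimerisation) or needs carbonyl groups on the stereocentres. In 8 the vicinal cis relation is stored as a 2,5-relation across nitrogen, which is easy to set and not strained. The forward step must N-aminate 8 to the 1,1-diazene 9, lose N2 and close the ring with retention, while the oxidant leaves the alkynes alone; the triisopropylsilyl caps are chosen for that.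

**8 to 7 to 6.** The N–H of 8 is traced to the tert-butyl carbamate 7, and the two C(sp)–Si bonds of 7 to the terminal diyne 6. The carbamate is needed for the aldehyde and acetylide chemistry earlier on, and the silyl groups are needed only from the ring contraction onward. Both operations are routine; the forward demand is a base that removes the alkyne protons without touching the propargylic α-amino C–H bonds.

**6 to 4 (through 5).** Each C≡C bond is cut so that the ring-bound alkyne carbon goes back to an ester carbon and the terminal carbon to a one-carbon diazophosphonate reagent. No bond to a ring stereocentre is made or broken, so the cis relation of the diester 4 is carried unchanged. This is preferred to adding alkynyl nucleophiles to an iminium ion, which would give cis/trans mixtures. The forward reaction has to pass through the α-amino dialdehyde 5 without letting it epimerise.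

**4 to 3 to 1 and 2.** The carbamate 4 comes from the N-benzyl diester 3 by exchange of the nitrogen substituent, and the two C–N bonds of 3 are cut to benzylamine 2 and diethyl meso-2,5-dibromoadipate 1. Double SN2 displacement with inversion at both carbons turns the meso dibromide into the meso, cis pyrrolidine, so the stereochemistry of 13 is bought with a commercial acyclic compound.

## Roads not taken

Alternative 1: The C1–C4 and C2–C3 bonds are cut, and the ring is built by [2+2] photocycloaddition of maleic anhydride A1 and ethylene A2 under triplet sensitisation, which gives cis-cyclobutane-1,2-dicarboxylic anhydride A3.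
- Forward: reduction and reoxidation of A3 would lead to cis-cyclobutane-1,2-dicarbaldehyde A4, homologation of A4 to the diyne 12, and then the same Sonogashira coupling with 11.
- Merits: the cis relation is forced by the ring fusion of A3, the two partners A1 and A2 are commodity chemicals, and the photocycloaddition is of long standing. At about five operations this road is shorter than the chosen one and its key step is better established.
- Weak points: in A4 both stereocentres are α to a carbonyl group on a ring where trans is clearly the more stable arrangement, so the base of an alkynylation would pull toward trans. Gaseous A2 under irradiation also needs dedicated apparatus.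
- Comparison: the chosen plan sets against the shorter route that it makes the vicinal cis relation only when the ring carbons are no longer acidic, and that its own epimerisable stage 5 is a 2,5-disubstituted carbamate with no comparable bias toward trans.

Alternative 2: The C3–C4 bond is cut and closed by an intramolecular alkylation held in a cyclohexene.
- Forward: cis-4,5-bis(iodomethyl)cyclohexene A5, reached by a Diels–Alder, reduction and iodination sequence, is treated with t-BuLi. Lithium–iodine exchange at one arm of A5 and displacement of the other iodide give cis-bicyclo[4.2.0]oct-3-ene A6. Ozonolysis of A6 would give cis-cyclobutane-1,2-diacetaldehyde A7, and each CH2–CHO arm of A7 would then be converted into a terminal alkyne to reach 12.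
- Merits: the cis relation comes from the Diels–Alder reaction, and the ring stereocentres never sit next to a carbonyl group. On stereochemical security this road is better than the chosen one.
- Weak points: A6 is a volatile hydrocarbon, and the double aldehyde-to-alkyne conversion of A7 (enol sulfonylation, then elimination) is the least reliable operation; elimination toward the ring would destroy the stereocentre.
- Comparison: the length is about the same (seven operations). The chosen plan offers a well-behaved alkynylation in place of that end game, at the price of an untested substitution pattern in its key step.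

Alternative 3: The C1–C2 and C2–C3 bonds are cut and the ring is built convergently with one bithienylalkyne already in place.
- Forward: 3-(2,2'-bithiophen-5-yl)propynal A8 reacts with diphenylsulfonium cyclopropylide A9 to give 2-[(2,2'-bithiophen-5-yl)ethynyl]-1-oxaspiro[2.2]pentane A10, which rearranges with LiBF4 to 2-[(2,2'-bithiophen-5-yl)ethynyl]cyclobutan-1-one A11. The lithium acetylide of 5-ethynyl-2,2'-bithiophene A12 adds to the ketone of A11 to give the tertiary alcohol A13, which is ionised and reduced with a silane (Et3SiH) to 13.
- Merits: convergent, about five steps in the longest line, and it avoids both the volatile diyne 12 and a late twofold Sonogashira coupling. In those respects it is better than the chosen plan.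
- Weak points: the cis relation rests on hydride delivery to the ionised propargylic carbon of A13 anti to a slim alkynyl neighbour, a selectivity with little to enforce it. Ionisation can also end in cyclopropylcarbinyl rearrangement, reduction at the allenyl terminus or proton loss, and the acid needed endangers the bithiophenes.
- Comparison: the chosen plan replaces a stereoselective step of doubtful bias by a stereospecific one whose outcome is fixed by the meso starting material.

Key step: step 6

Assumption: the stereodescriptors of the target are read as the meso cis isomer (1R,2S), so only relative configuration has to be controlled.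

## Route

Step 1
Reactants: 1 diethyl meso-2,5-dibromoadipate; 2 benzylamine
Product: 3 diethyl cis-1-benzylpyrrolidine-2,5-dicarboxylate (meso, 2R,5S)
Conditions: K2CO3, toluene/H2O, reflux
Reagents that add atoms: none
Why: Twofold SN2 N-alkylation, the second a ring-closing displacement, proceeds with inversion at both bromide-bearing carbons, so the meso dibromide gives the meso cis-2,5-diester; both C–N stereocentres are set by the configuration of 1.

Step 2
Reactants: 3 diethyl cis-1-benzylpyrrolidine-2,5-dicarboxylate
Product: 4 diethyl cis-1-(tert-butoxycarbonyl)pyrrolidine-2,5-dicarboxylate
Conditions: H2 (1 atm), Pd(OH)2 on carbon, Boc2O, EtOH, rt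
Reagents that add atoms: di-tert-butyl dicarbonate, CC(C)(C)OC(=O)OC(=O)OC(C)(C)C
Why: Hydrogenolysis of the N-benzyl group with in situ acylation of the freed secondary amine by Boc2O; no stereocentre is touched, and the carbamate is what the aldehyde and acetylide steps require.

Step 3
Reactants: 4 diethyl cis-1-(tert-butoxycarbonyl)pyrrolidine-2,5-dicarboxylate
Product: 6 tert-butyl cis-2,5-diethynylpyrrolidine-1-carboxylate, via tert-butyl cis-2,5-diformylpyrrolidine-1-carboxylate 5 (not isolated)
Conditions: i-Bu2AlH, CH2Cl2, −78 °C; then MeOH, K2CO3, MeCOC(N2)P(O)(OMe)2, −78 °C to rt
Reagents that add atoms: dimethyl (1-diazo-2-oxopropyl)phosphonate, CC(=O)C(=[N+]=[N-])P(=O)(OC)OC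
Why: At −78 °C each ester is reduced only to the carbamate-chelated aluminium hemiacetal; MeOH/K2CO3 then releases dialdehyde 5 in the presence of the diazophosphonate, which homologates both formyl groups at once (Ohira–Bestmann variant of the Seyferth–Gilbert alkynylation), a one-flask protocol established for N-Boc α-amino esters with retention of the α-configuration. No stereocentre is made, and the cis relation is kept because 5 never accumulates.

Step 4
Reactants: 6 tert-butyl cis-2,5-diethynylpyrrolidine-1-carboxylate
Product: 7 tert-butyl cis-2,5-bis[(triisopropylsilyl)ethynyl]pyrrolidine-1-carboxylate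
Conditions: LiN(SiMe3)2, THF, −78 °C; then i-Pr3SiOTf, −78 to 0 °C
Reagents that add atoms: triisopropylsilyl trifluoromethanesulfonate, CC(C)[Si](C(C)C)(C(C)C)OS(=O)(=O)C(F)(F)F
Why: Deprotonation of the two terminal alkynes and C-silylation of the lithium acetylides by the silyl triflate; the amide base is too weak to remove the propargylic α-amino protons, so the cis relation is safe. The bulky i-Pr3Si caps are chosen because they withstand electrophilic trivalent iodine in step 6.

Step 5
Reactants: 7 tert-butyl cis-2,5-bis[(triisopropylsilyl)ethynyl]pyrrolidine-1-carboxylate
Product: 8 cis-2,5-bis[(triisopropylsilyl)ethynyl]pyrrolidine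
Conditions: CF3CO2H, CH2Cl2, 0 °C to rt; aq. NaHCO3
Reagents that add atoms: none
Why: Acidolysis of the tert-butyl carbamate with loss of isobutene and CO2; the C(sp)–Si bonds and the propargylic C–N bonds are stable to CF3CO2H, and the basic wash gives the free secondary amine needed for N-amination.

Step 6
Reactants: 8 cis-2,5-bis[(triisopropylsilyl)ethynyl]pyrrolidine
Product: 10 cis-1,2-bis[(triisopropylsilyl)ethynyl]cyclobutane, via 1,1-diazene 9 (not isolated)
Conditions: PhI(OH)OTs, NH2CO2NH4, CF3CH2OH, 80 °C (sealed tube)
Reagents that add atoms: none
Why: PhI(OH)OTs and the ammonia released from ammonium carbamate form an electrophilic iodonitrene that N-aminates the secondary amine of 8, and loss of PhI gives the 1,1-diazene 9 (the nitrogen taken from the carbamate leaves again in N2, so no reagent atom stays in 10). 9 extrudes N2 to a singlet 1,4-biradical with both radical centres propargylic, and the four-membered ring closes by radical–radical recombination of these two ends to the C1–C2 bond, a biradical collapse and not a polar exo or endo closure. The closest known reaction type is the iodonitrene-mediated contraction of 2-aryl and 2,5-disubstituted pyrrolidines to cyclobutanes, the one-flask form of the classical oxidation of N-aminopyrrolidines; alkynyl groups on both α-carbons are an untested substitution pattern within that class. Both new stereocentres (C1 and C2) are set by substrate control: the cis arrangement of the meso pyrrolidine is carried over with retention at each carbon because singlet recombination is faster than rotation about the C1–C4 and C2–C3 bonds. The step needs ring closure to outrun beta-scission of the C3–C4 bond (which would give two molecules of silyl enyne) and coupling at the propargylic, not the allenyl, terminus; the latter is secured because allenyl coupling would have to form a six-membered cyclic allene and is shielded by the i-Pr3Si groups, the former rests on the short lifetime of the singlet and on the lowest temperature at which 9 still loses N2. It also needs the oxidant to react only at nitrogen, which the i-Pr3Si caps secure, since terminal or Me3Si alkynes would be turned into alkynyliodonium salts by trivalent iodine and bithiophenes would be oxidised.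

Step 7
Reactants: 10 cis-1,2-bis[(triisopropylsilyl)ethynyl]cyclobutane; 11 5-bromo-2,2'-bithiophene
Product: 13 isocardopatine (cis-1,2-bis[(2,2'-bithiophen-5-yl)ethynyl]cyclobutane), via cis-1,2-diethynylcyclobutane 12 (not isolated)
Conditions: Bu4NF, THF, 0 °C to rt; then 11 (2.2 equiv), Pd(PPh3)4, CuI, i-Pr2NH, 45 °C, degassed, dark
Reagents that add atoms: 5-bromo-2,2'-bithiophene (second equivalent of 11), Brc1ccc(-c2cccs2)s1
Why: Fluoride cleaves both C(sp)–Si bonds to the volatile diyne 12, which is coupled at both termini in the same flask by Sonogashira reaction (oxidative addition of zerovalent palladium into the thienyl C–Br bond, transmetalation of the acetylide formed with CuI, reductive elimination), consuming two molecules of 11, one per alkyne. The ring stereocentres are not involved, and the mild temperature spares the strained cis-1,5-diyne.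

## Compound list

1 | diethyl meso-2,5-dibromoadipate (2R,5S) | CCOC(=O)[C@@H](Br)CC[C@@H](Br)C(=O)OCC | starting material
2 | benzylamine | NCc1ccccc1 | starting material
3 | diethyl cis-1-benzylpyrrolidine-2,5-dicarboxylate (meso) | CCOC(=O)[C@@H]1CC[C@H](C(=O)OCC)N1Cc1ccccc1 | intermediate
4 | diethyl cis-1-(tert-butoxycarbonyl)pyrrolidine-2,5-dicarboxylate (meso) | CCOC(=O)[C@@H]1CC[C@H](C(=O)OCC)N1C(=O)OC(C)(C)C | intermediate
5 | tert-butyl cis-2,5-diformylpyrrolidine-1-carboxylate (meso) | O=C[C@@H]1CC[C@H](C=O)N1C(=O)OC(C)(C)C | intermediate
6 | tert-butyl cis-2,5-diethynylpyrrolidine-1-carboxylate (meso) | C#C[C@@H]1CC[C@H](C#C)N1C(=O)OC(C)(C)C | intermediate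
7 | tert-butyl cis-2,5-bis[(triisopropylsilyl)ethynyl]pyrrolidine-1-carboxylate (meso) | CC(C)[Si](C(C)C)(C(C)C)C#C[C@@H]1CC[C@H](C#C[Si](C(C)C)(C(C)C)C(C)C)N1C(=O)OC(C)(C)C | intermediate
8 | cis-2,5-bis[(triisopropylsilyl)ethynyl]pyrrolidine (meso) | CC(C)[Si](C(C)C)(C(C)C)C#C[C@@H]1CC[C@H](C#C[Si](C(C)C)(C(C)C)C(C)C)N1 | intermediate
9 | cis-2,5-bis[(triisopropylsilyl)ethynyl]pyrrolidine-derived 1,1-diazene (N-nitrene, meso) | CC(C)[Si](C(C)C)(C(C)C)C#C[C@@H]1CC[C@H](C#C[Si](C(C)C)(C(C)C)C(C)C)[N+]1=[N-] | intermediate
10 | cis-1,2-bis[(triisopropylsilyl)ethynyl]cyclobutane (meso, 1R,2S) | CC(C)[Si](C(C)C)(C(C)C)C#C[C@@H]1CC[C@@H]1C#C[Si](C(C)C)(C(C)C)C(C)C | intermediate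
11 | 5-bromo-2,2'-bithiophene | Brc1ccc(-c2cccs2)s1 | starting material
12 | cis-1,2-diethynylcyclobutane (meso) | C#C[C@@H]1CC[C@@H]1C#C | intermediate
13 | isocardopatine, cis-1,2-bis[(2,2'-bithiophen-5-yl)ethynyl]cyclobutane (meso, 1R,2S) | C(#C[C@@H]1CC[C@@H]1C#Cc1ccc(-c2cccs2)s1)c1ccc(-c2cccs2)s1 | target

## Step count and least certain steps

Total steps: 7. Longest linear sequence: 7 (1 to 13); 11 enters in the last step.

**Step 6 (key step).** Three things are most likely to go wrong:
- beta-scission of the propargyl-stabilised 1,4-biradical to two enyne fragments in place of ring closure;
- partial loss of stereoretention if the stabilised biradical lives long enough to rotate;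
- attack of the excess trivalent iodine reagent on the amine α-C–H bonds (dehydrogenation to an imine) or on the alkynes.

Fallback: generate the same diazene stepwise and cold, without an electrophilic iodine reagent in excess. The route is left at 8, which is N-nitrosated (t-BuONO, CH2Cl2) to cis-1-nitroso-2,5-bis[(triisopropylsilyl)ethynyl]pyrrolidine F1. F1 is reduced with LiAlH4 in Et2O at 0 °C to cis-1-amino-2,5-bis[(triisopropylsilyl)ethynyl]pyrrolidine F2. F2 is oxidised with HgO (divalent mercury) in Et2O at 0 °C to rt, the classical oxidation of N-aminopyrrolidines, to the diazene 9, which loses N2; the route is rejoined at 10.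

**Step 3.** Collapse of the aluminium hemiacetal before the quench would cause over-reduction of one arm to the alcohol, and the α-amino dialdehyde 5 may epimerise in K2CO3/MeOH, eroding the cis relation; homologation of only one arm is also possible.

Fallback: separate reduction from alkynylation and use a non-basic olefination. Setting out from 4, LiBH4 in THF gives tert-butyl cis-2,5-bis(hydroxymethyl)pyrrolidine-1-carboxylate F3. Swern oxidation with i-Pr2NEt gives 5, which is used crude. Corey–Fuchs olefination (CBr4, PPh3, CH2Cl2, 0 °C) gives tert-butyl cis-2,5-bis(2,2-dibromovinyl)pyrrolidine-1-carboxylate F4. Treatment of F4 with n-BuLi in THF at −78 °C and trapping of the dilithium diacetylide with i-Pr3SiOTf returns to the route at 7, bypassing 6.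

**Step 7.** The free diyne 12 may be lost by evaporation or oligomerised by oxidative homocoupling promoted by CuI if traces of oxygen are present, and the second coupling may stall, leaving mono-coupled material.

Fallback: reverse the polarity of the coupling so that no free terminal diyne and no CuI are involved. Setting out from 10, desilylative bromination (AgF, N-bromosuccinimide, MeCN, rt, dark) gives cis-1,2-bis(bromoethynyl)cyclobutane F5. In a second flask 11 is converted by n-BuLi and then ZnCl2 (THF, −78 °C to rt) into (2,2'-bithiophen-5-yl)zinc chloride F6. Negishi coupling of F5 with two equivalents of F6 under Pd(PPh3)4 in THF at rt rejoins the route at 13.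

**Step 1.** Bromide liberated in the first displacement can exchange with the remaining C–Br centre, or the α-bromo ester can enolise, before ring closure; either process erodes the meso configuration and lets material of trans configuration contaminate 3.

Fallback: replace chromatographic separation by a chemical filter that only the cis isomer can pass. Setting out from 3 of eroded cis purity, saponification (NaOH, aq. EtOH, then acid) gives cis-1-benzylpyrrolidine-2,5-dicarboxylic acid F7, with any trans material carried along. Warming in Ac2O closes only the cis diacid F7 to the bridged anhydride 8-benzyl-3-oxa-8-azabicyclo[3.2.1]octane-2,4-dione F8, which is crystallised; material of trans configuration cannot cyclise and stays in the mother liquor. Fischer esterification of F8 (EtOH, H2SO4, reflux) returns to the route at pure 3.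

## Further compounds

F1 | step 6 | cis-1-nitroso-2,5-bis[(triisopropylsilyl)ethynyl]pyrrolidine | CC(C)[Si](C(C)C)(C(C)C)C#C[C@@H]1CC[C@H](C#C[Si](C(C)C)(C(C)C)C(C)C)N1N=O
F2 | step 6 | cis-1-amino-2,5-bis[(triisopropylsilyl)ethynyl]pyrrolidine | CC(C)[Si](C(C)C)(C(C)C)C#C[C@@H]1CC[C@H](C#C[Si](C(C)C)(C(C)C)C(C)C)N1N
F3 | step 3 | tert-butyl cis-2,5-bis(hydroxymethyl)pyrrolidine-1-carboxylate | OC[C@@H]1CC[C@H](CO)N1C(=O)OC(C)(C)C
F4 | step 3 | tert-butyl cis-2,5-bis(2,2-dibromovinyl)pyrrolidine-1-carboxylate | BrC(Br)=C[C@@H]1CC[C@H](C=C(Br)Br)N1C(=O)OC(C)(C)C
F5 | step 7 | cis-1,2-bis(bromoethynyl)cyclobutane | BrC#C[C@@H]1CC[C@@H]1C#CBr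
F6 | step 7 | (2,2'-bithiophen-5-yl)zinc chloride | Cl[Zn]c1ccc(-c2cccs2)s1
F7 | step 1 | cis-1-benzylpyrrolidine-2,5-dicarboxylic acid | OC(=O)[C@@H]1CC[C@H](C(O)=O)N1Cc1ccccc1
F8 | step 1 | 8-benzyl-3-oxa-8-azabicyclo[3.2.1]octane-2,4-dione | O=C2OC(=O)[C@@H]1CC[C@H]2N1Cc1ccccc1
A1 | alternative 1 | maleic anhydride | O=C1OC(=O)C=C1
A2 | alternative 1 | ethylene | C=C
A3 | alternative 1 | cis-cyclobutane-1,2-dicarboxylic anhydride | O=C1OC(=O)[C@@H]2CC[C@H]12
A4 | alternative 1 | cis-cyclobutane-1,2-dicarbaldehyde | O=C[C@@H]1CC[C@@H]1C=O
A5 | alternative 2 | cis-4,5-bis(iodomethyl)cyclohexene | IC[C@@H]1CC=CC[C@@H]1CI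
A6 | alternative 2 | cis-bicyclo[4.2.0]oct-3-ene | C1=CC[C@@H]2CC[C@@H]2C1
A7 | alternative 2 | cis-cyclobutane-1,2-diacetaldehyde | O=CC[C@@H]1CC[C@@H]1CC=O
A8 | alternative 3 | 3-(2,2'-bithiophen-5-yl)propynal | O=CC#Cc1ccc(-c2cccs2)s1
A9 | alternative 3 | diphenylsulfonium cyclopropylide | c1ccc(cc1)[S+](c1ccccc1)[C-]1CC1
A10 | alternative 3 | 2-[(2,2'-bithiophen-5-yl)ethynyl]-1-oxaspiro[2.2]pentane (racemic, one enantiomer drawn) | C1CC12O[C@@H]2C#Cc3ccc(-c4cccs4)s3
A11 | alternative 3 | 2-[(2,2'-bithiophen-5-yl)ethynyl]cyclobutan-1-one (racemic, one enantiomer drawn) | O=C1CC[C@@H]1C#Cc1ccc(-c2cccs2)s1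
A12 | alternative 3 | 5-ethynyl-2,2'-bithiophene | C#Cc1ccc(-c2cccs2)s1
A13 | alternative 3 | 1,2-bis[(2,2'-bithiophen-5-yl)ethynyl]cyclobutan-1-ol (racemic, carbinol configuration not defined) | OC1(C#Cc2ccc(-c3cccs3)s2)CC[C@@H]1C#Cc1ccc(-c2cccs2)s1
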